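## The problem

The target (12) is a depside with no stereocentre. It consists of two benzene rings, each carrying six substituents, joined only by an aryl ester. Ring A is a methyl salicylate (C1 CO2Me, C2 OH, C3 Me, C4 O-acyl, C5 Me, C6 Me). Ring B is the benzoyl part (C1' C=O, C2' Me, C3' Cl, C4' OH, C5' Me, C6' OMe). All control is therefore regiochemical and chemoselective: each ring has to be filled in a defined order, and ring B needs chlorine ortho and the carbonyl para to the C4' oxygen, with the C6' and C4' oxygens differentiated as ether and phenol. The hard bond is the ester. Its carbonyl lies between C1', flanked by the C2' methyl and the C6' methoxy group, and the C4 oxygen, flanked by the C3 and C5 methyls, so ordinary acyl substitution must pass through a tetrahedral intermediate crowded from both sides. The groups that will not take rough treatment are the depside ester and the methyl salicylate (hydroxide, strong nucleophiles), the C3'–Cl bond (hydrogenolysis, reactive low-valent metals) and the free phenols (oxidants). The enabling feature is that the ester carbonyl is a single carbon with no substituent of its own, so it can be delivered as carbon monoxide between an iodide at C1' and the C4 hydroxyl. C1' lies para to the C4' oxygen, where electrophilic iodination occurs naturally, and a C–I bond reacts with palladium well before the C3'–Cl bond. In ring A the C2 hydroxyl is hydrogen-bonded to the C1 ester while the C4 hydroxyl is para to it and more acidic, so the two phenols are already distinguished.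

## Retrosynthesis

**12 from 11.** The last operation cuts only the O–CH2 bond of a methoxymethyl ether on the C4' oxygen. This phenol must be masked during ester formation because a free hydroxyl para to the iodide would compete as a nucleophile and give oligoesters. The methoxymethyl group is chosen because it is small, stable to base, phosphine, palladium and CO, and comes off with acid in methanol. The ester of 11, hindered on both flanks, should resist those conditions. The C2 hydroxyl of ring A is left free throughout. Its hydrogen bond to the C1 ester is expected to keep it out of the acylation, which saves a three-step protection sequence.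

**11 from 5, 10 and 9.** Two bonds are cut at once, C1'–C(=O) and C(=O)–O4, giving aryl iodide 5, carbon monoxide 10 and phenol 9. The neighbouring cut, C(=O)–O alone, would need the 2,6-disubstituted benzoic acid and would force a 2,6-dimethylphenol onto a carbonyl shielded by two ortho groups; the acid itself would most simply come from the same aryl halide. Bringing the carbonyl in as CO lets each crowded ring bond to a planar acyl carbon held on palladium. The precursors are two monocyclic, achiral arenes. The forward reaction has to meet three demands:
- oxidative addition at C–I and not at C–Cl;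
- CO insertion ahead of direct C–O coupling;
- acylation at O4 and not at O2.

**9 from 6 via 8.** Ring A is cut at the C5–CH3 bond. Methyl 2,4-dihydroxy-3,6-dimethylbenzoate (6) is a bulk chemical that already carries every other substituent, and C5 is its only free ring position. Direct methylation of the phenoxide would give C- and O-alkylation mixtures, so the methyl group is introduced as a formyl group (8, through the α-chloro ether 7) and reduced. The formylation has no regiochemical choice to make, and the reduction has no free ring position at which benzylic cations could be intercepted.

**5 from 1 via 2, 3 and 4.** Ring B is cut at the O–CH2OMe bond (5 to 4), the C–I bond (4 to 3), the C–Cl bond (3 to 2) and one O–CH3 bond (2 to 1). 2,5-Dimethylresorcinol (1) has a mirror plane, so monomethylation gives a single monoether 2 and fixes which oxygen becomes the C6' methoxy group. Chlorine is put in before iodine for two reasons. In 2 the position that must take chlorine is the only free site ortho to the hydroxyl and is also para to the methoxy group, so an ortho-directing chlorination is reinforced by the ether. After that, iodination of 3 has only one position left, para to the hydroxyl. Iodinating first would rest on an unaided para/ortho preference between two similarly flanked sites. Each step removes one substituent, and the sequence ends at a commercial diol.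

## Roads not taken

**Alternative 1:** The cut is made inside ring A, not at the ester. C1–C2, C2–C3, C4–C5 and C5–C6 are disconnected, leading back to diazoketone A2 (methyl (2E)-5-diazo-3-methyl-4-oxohex-2-enoate) and siloxyalkyne A3 (tri(propan-2-yl)(prop-1-yn-1-yloxy)silane). In the forward direction, irradiation of A2 would cause Wolff rearrangement to a vinylketene. A [2+2] cycloaddition with A3, 4-electron opening of the cyclobutenone, 6-electron closure and enolisation would then give A1 (methyl 2-hydroxy-3,5,6-trimethyl-4-[tri(propan-2-yl)silyloxy]benzoate).
- Merits: every substituent of ring A is placed by the connectivity of two acyclic pieces, and the two oxygens emerge differentiated, one free and one silylated. That is a cleaner distinction than the hydrogen-bond argument the chosen plan relies on in its key step.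
- Weak points: desilylation of A1 only leads to phenol 9, which the chosen plan reaches in two steps from a commodity chemical. A2 and A3 each need several steps of sensitive chemistry, and a photochemical step is added. The ester, which is the real difficulty, is left unsolved.
- Comparison: against the better oxygen differentiation, the chosen plan sets the short access to 9 and the well-known selectivity of 2,4-dihydroxybenzoates for reaction at O4.

**Alternative 2:** Ring B is cut at C1'–C6' and C2'–C3' and grown on ring A. Phenol 9 would be acylated with a but-2-ynoyl group to give ynoate A5 (methyl 4-(but-2-ynoyloxy)-2-hydroxy-3,5,6-trimethylbenzoate). A Diels–Alder reaction with diene A6 ([(4,4-dimethoxy-3-methylbuta-1,3-dien-2-yl)oxy]trimethylsilane), loss of methanol and desilylation would give A4 (methyl 2-hydroxy-4-[(4-hydroxy-2-methoxy-3,6-dimethylbenzoyl)oxy]-3,5,6-trimethylbenzoate). Chlorination of A4 at C3', its only aromatic C–H, would give 12.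
- Merits: the ester bond is made while the acyl group is a slender rod, which removes the steric problem at its source. No protecting group is needed, and on paper the route is about as short as the chosen one.
- Weak points: a β-methyl ynoate is a sluggish dienophile. The cycloaddition must join the ynoate α-carbon to the fully substituted ketene-acetal terminus of A6, so the congestion returns in the C1'–C6' bond, and the heat this needs works against a hydrolytically and thermally fragile diene. The final chlorination acts on two electron-rich, fully substituted phenol rings, where ipso attack is a concern.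
- Comparison: the chosen plan sets against the step count the fact that every substituent of ring B, chlorine included, is in place before coupling, and that its key step belongs to a known catalytic reaction class and does not rest on an untested cycloaddition.

**Alternative 3:** The ester C(=O)–O bond and C1'–C2' are cut, so that ring B comes from a polyketide-like chain. Heating dioxinone A8 (6-(3,5-dioxohexan-2-yl)-2,2-dimethyl-4H-1,3-dioxin-4-one) would release acetone and an acylketene. Phenol A9 (methyl 2-(benzyloxy)-4-hydroxy-3,5,6-trimethylbenzoate) would capture it, and base-induced aldol closure and dehydration would give A7 (methyl 2-(benzyloxy)-4-[(2,4-dihydroxy-3,6-dimethylbenzoyl)oxy]-3,5,6-trimethylbenzoate).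
- Merits: an acylketene is linear, highly electrophilic and formed under neutral conditions. For the ester-forming event alone this is probably the most dependable way to acylate a 2,6-dimethylphenol, and on that point it is better than the carbonylation.
- Weak points: A7 still lacks the C6' O-methyl group and the C3' chlorine. The hydroxyl to be methylated is the one hydrogen-bonded to the depside carbonyl, so the C4' hydroxyl must first be masked, and the methylation then needs base on a base-sensitive depside. Chlorination and two deprotections follow, one of them a benzyl hydrogenolysis next to C–Cl. A8 and A9 each need several steps.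
- Comparison: the chosen plan needs one mild step after the coupling and no late differentiation of ring B oxygens. It accepts a less proven ester-forming step in exchange.

Key step: step 7

## Route

Remark on the chemistry: the target has no stereocentre, so no stereodescriptors are needed; carbon monoxide is numbered (10) because its carbon becomes the ester carbonyl.

Step 1
Reactants: 1 2,5-dimethylbenzene-1,3-diol
Product: 2 3-methoxy-2,5-dimethylphenol
Conditions: MeI (1.0 equiv), K2CO3 (1.0 equiv), acetone, reflux
Reagents that add atoms: iodomethane, SMILES CI
Why: Williamson O-methylation; the two hydroxyls of 1 are equivalent, so a single monoether should form, to be separated from diether and unreacted diol (recyclable) by chromatography.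

Step 2
Reactants: 2 3-methoxy-2,5-dimethylphenol
Product: 3 6-chloro-3-methoxy-2,5-dimethylphenol
Conditions: SO2Cl2 (1.0 equiv), 2,2,6,6-tetramethylpiperidine (5 mol%), toluene, 0 °C to rt
Reagents that add atoms: sulfuryl chloride, SMILES O=S(=O)(Cl)Cl
Why: Amine-catalysed ortho-selective chlorination of a phenol with sulfuryl chloride; the chlorinating species is held by hydrogen bonding to the hydroxyl and delivered to C6, the only free ortho position, which is also para to the methoxy group.

Step 3
Reactants: 3 6-chloro-3-methoxy-2,5-dimethylphenol
Product: 4 2-chloro-4-iodo-5-methoxy-3,6-dimethylphenol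
Conditions: NIS (1.05 equiv), TsOH·H2O (10 mol%), MeCN, 0 °C to rt, dark
Reagents that add atoms: N-iodosuccinimide, SMILES O=C1CCC(=O)N1I
Why: Electrophilic aromatic iodination; the one remaining ring position is para to the hydroxyl and ortho to the methoxy group, so no regiochemical choice arises.

Step 4
Reactants: 4 2-chloro-4-iodo-5-methoxy-3,6-dimethylphenol
Product: 5 2-chloro-4-iodo-5-methoxy-1-(methoxymethoxy)-3,6-dimethylbenzene
Conditions: NaH, then MOMCl, THF–DMF, 0 °C to rt
Reagents that add atoms: chloromethyl methyl ether, SMILES COCCl
Why: O-alkylation of the sodium phenoxide with a small, highly reactive α-chloro ether; the acidity of the ortho-chlorophenol makes deprotonation easy despite the two flanking groups.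

Step 5
Reactants: 6 methyl 2,4-dihydroxy-3,6-dimethylbenzoate
Product: 8 methyl 5-formyl-2,4-dihydroxy-3,6-dimethylbenzoate, via methyl 5-[chloro(methoxy)methyl]-2,4-dihydroxy-3,6-dimethylbenzoate 7 (not isolated)
Conditions: Cl2CHOMe, TiCl4, CH2Cl2, 0 °C to rt; then ice-cold 1 M HCl
Reagents that add atoms: dichloromethyl methyl ether, SMILES COC(Cl)Cl; water, SMILES O
Why: Rieche formylation; C5 is the only free ring position, ortho to the C4 hydroxyl and para to the C2 hydroxyl, and the α-chloro ether 7 is hydrolysed to the aldehyde on aqueous work-up.

Step 6
Reactants: 8 methyl 5-formyl-2,4-dihydroxy-3,6-dimethylbenzoate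
Product: 9 methyl 2,4-dihydroxy-3,5,6-trimethylbenzoate
Conditions: Et3SiH (3 equiv), TFA, CH2Cl2, rt
Reagents that add atoms: none
Why: Ionic hydrogenation of an electron-rich aryl aldehyde to a methyl group; the benzylic cation is stabilised by the ortho and para hydroxyls, and with every ring position occupied it cannot be intercepted by Friedel–Crafts dimerisation.

Step 7
Reactants: 5 2-chloro-4-iodo-5-methoxy-1-(methoxymethoxy)-3,6-dimethylbenzene, 9 methyl 2,4-dihydroxy-3,5,6-trimethylbenzoate, 10 carbon monoxide
Product: 11 methyl 4-{[3-chloro-6-methoxy-4-(methoxymethoxy)-2,5-dimethylbenzoyl]oxy}-2-hydroxy-3,5,6-trimethylbenzoate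
Conditions: Pd(OAc)2 (5 mol%), Xantphos (7.5 mol%), K3PO4 (2 equiv), CO (5 bar), 4 Å molecular sieves, toluene, 100 °C
Reagents that add atoms: none
Why: Palladium-catalysed aryloxycarbonylation of an aryl iodide is a known three-component ester synthesis, applied here to two di-ortho-substituted partners. Zerovalent palladium formed from Pd(OAc)2 and Xantphos inserts into the C1'–I bond of 5, which is far weaker than the C3'–Cl bond, so the chloride should stay untouched. CO then inserts into the crowded aryl–palladium bond, a step favoured because it moves the metal from the flanked ring carbon to an acyl carbon one atom further out. The potassium phenoxide of 9 displaces iodide on divalent palladium, and C–O reductive elimination, eased by the wide bite angle of Xantphos, releases ester 11 and regenerates zerovalent palladium. Each hindered ring therefore bonds to a planar carbonyl carbon held on the metal, and no tetrahedral intermediate between the two rings is needed. No ring is closed and no stereocentre is formed. Carbonylative coupling over direct C–O coupling is secured by the CO pressure and by fast insertion at a di-ortho-substituted aryl–palladium bond. Acylation at O4 over O2 is secured by the substrate, since the C4 hydroxyl is para to the ester and the more acidic, whereas the C2 hydroxyl is tied up in a hydrogen bond to the C1 ester carbonyl.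

Step 8
Reactants: 11 methyl 4-{[3-chloro-6-methoxy-4-(methoxymethoxy)-2,5-dimethylbenzoyl]oxy}-2-hydroxy-3,5,6-trimethylbenzoate
Product: 12 methyl 4-[(3-chloro-4-hydroxy-6-methoxy-2,5-dimethylbenzoyl)oxy]-2-hydroxy-3,5,6-trimethylbenzoate
Conditions: HCl (1.25 M in MeOH), THF, 40 °C
Reagents that add atoms: none
Why: Acid-catalysed acetal exchange transfers the methoxymethyl group to methanol as dimethoxymethane; the depside ester and the methyl ester are each flanked on both sides and should resist acid methanolysis, and neither ring has a free position for the methoxymethyl cation to attack.

## Compound list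

1 | 2,5-dimethylbenzene-1,3-diol | Cc1cc(O)c(C)c(O)c1 | starting material
2 | 3-methoxy-2,5-dimethylphenol | COc1cc(C)cc(O)c1C | intermediate
3 | 6-chloro-3-methoxy-2,5-dimethylphenol | COc1cc(C)c(Cl)c(O)c1C | intermediate
4 | 2-chloro-4-iodo-5-methoxy-3,6-dimethylphenol | COc1c(I)c(C)c(Cl)c(O)c1C | intermediate
5 | 2-chloro-4-iodo-5-methoxy-1-(methoxymethoxy)-3,6-dimethylbenzene | COCOc1c(Cl)c(C)c(I)c(OC)c1C | intermediate
6 | methyl 2,4-dihydroxy-3,6-dimethylbenzoate | COC(=O)c1c(C)cc(O)c(C)c1O | starting material
7 | methyl 5-[chloro(methoxy)methyl]-2,4-dihydroxy-3,6-dimethylbenzoate (racemic at the benzylic carbon, not isolated) | COC(=O)c1c(C)c(C(Cl)OC)c(O)c(C)c1O | intermediate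
8 | methyl 5-formyl-2,4-dihydroxy-3,6-dimethylbenzoate | COC(=O)c1c(C)c(C=O)c(O)c(C)c1O | intermediate
9 | methyl 2,4-dihydroxy-3,5,6-trimethylbenzoate | COC(=O)c1c(C)c(C)c(O)c(C)c1O | intermediate
10 | carbon monoxide | [C-]#[O+] | starting material
11 | methyl 4-{[3-chloro-6-methoxy-4-(methoxymethoxy)-2,5-dimethylbenzoyl]oxy}-2-hydroxy-3,5,6-trimethylbenzoate | COCOc1c(Cl)c(C)c(C(=O)Oc2c(C)c(C)c(C(=O)OC)c(O)c2C)c(OC)c1C | intermediate
12 | methyl 4-[(3-chloro-4-hydroxy-6-methoxy-2,5-dimethylbenzoyl)oxy]-2-hydroxy-3,5,6-trimethylbenzoate | COC(=O)c1c(C)c(C)c(OC(=O)c2c(C)c(Cl)c(O)c(C)c2OC)c(C)c1O | target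

## Step count and least certain steps

Total step count: 8. Longest linear sequence: 6 steps (1 to 2 to 3 to 4 to 5 to 11 to 12). The ring A branch (6 to 8 to 9) contributes 2 steps and joins at step 7.

**Step 7 (key step).** The most likely failure is slow capture of the aroyl–palladium species by the hindered phenoxide. The catalyst could then decay to palladium black under CO, or the acyl group could be lost to adventitious water. Partial acylation at the C2 oxygen is a lesser concern. The fallback sets out from 5, returns at 11, and forms the same two bonds in separate operations. Iodine–lithium exchange on 5 (n-BuLi, THF, −78 °C) followed by CO2 should give 3-chloro-6-methoxy-4-(methoxymethoxy)-2,5-dimethylbenzoic acid F1. Cyanuric fluoride and pyridine in CH2Cl2 should convert it into 3-chloro-6-methoxy-4-(methoxymethoxy)-2,5-dimethylbenzoyl fluoride F2, the smallest activated acyl derivative. Warming F2 with the potassium phenoxide of 9 (K2CO3, MeCN) should give 11.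

**Step 2.** Uncatalysed background chlorination of the very electron-rich ring could place chlorine para to the hydroxyl or lead to double chlorination, eroding the amine-directed ortho selectivity. The fallback sets out from 2, returns at 3, and replaces hydroxyl-directed delivery with electronic control by the ether. Acetylation (Ac2O, pyridine) should give 3-methoxy-2,5-dimethylphenyl acetate F3, in which the methoxy group is the only strong donor. Chlorination (SO2Cl2, CH2Cl2, 0 °C) should then go para to it, giving 2-chloro-5-methoxy-3,6-dimethylphenyl acetate F4. Methanolysis (K2CO3, MeOH) should release 3.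

**Step 3.** Iodination at a carbon flanked by a methoxy and a methyl group may be slow and, under acid, reversible. Oxidation of the electron-rich chlorophenol by the iodinating agent could compete. The fallback sets out from 3, returns at 11, and changes the halide carried into the coupling. Bromination (NBS, MeCN, 0 °C), which is less sensitive to crowding and not reversible, should give 4-bromo-2-chloro-5-methoxy-3,6-dimethylphenol F5. Protection as in step 4 should give 4-bromo-2-chloro-5-methoxy-1-(methoxymethoxy)-3,6-dimethylbenzene F6. F6 would enter the carbonylation with 9 and 10 under the conditions of step 7 at a somewhat higher temperature; this ligand system is well suited to aryl bromides, and C–Br still reacts ahead of C–Cl.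

**Step 8.** Cleavage of the methoxymethyl ether at the flanked C4' oxygen may be sluggish. Forcing the acid could then bring on methanolysis of the depside ester. The fallback sets out from 4, returns at 12, and replaces the acetal with a fluoride-labile silyl ether. Silylation of 4 (iPr3SiCl, imidazole, DMF) should give (2-chloro-4-iodo-5-methoxy-3,6-dimethylphenoxy)tri(propan-2-yl)silane F7. Carbonylation of F7 with 9 and 10 under the conditions of step 7 should give methyl 4-({3-chloro-6-methoxy-2,5-dimethyl-4-[tri(propan-2-yl)silyloxy]benzoyl}oxy)-2-hydroxy-3,5,6-trimethylbenzoate F8. Buffered fluoride (Bu4NF, AcOH, THF, 0 °C) should then give 12 without any acid or alcohol present.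

## Further compounds

F1 | step 7 | 3-chloro-6-methoxy-4-(methoxymethoxy)-2,5-dimethylbenzoic acid | COCOc1c(Cl)c(C)c(C(=O)O)c(OC)c1C
F2 | step 7 | 3-chloro-6-methoxy-4-(methoxymethoxy)-2,5-dimethylbenzoyl fluoride | COCOc1c(Cl)c(C)c(C(F)=O)c(OC)c1C
F3 | step 2 | 3-methoxy-2,5-dimethylphenyl acetate | COc1cc(C)cc(OC(C)=O)c1C
F4 | step 2 | 2-chloro-5-methoxy-3,6-dimethylphenyl acetate | COc1cc(C)c(Cl)c(OC(C)=O)c1C
F5 | step 3 | 4-bromo-2-chloro-5-methoxy-3,6-dimethylphenol | COc1c(Br)c(C)c(Cl)c(O)c1C
F6 | step 3 | 4-bromo-2-chloro-5-methoxy-1-(methoxymethoxy)-3,6-dimethylbenzene | COCOc1c(Cl)c(C)c(Br)c(OC)c1C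
F7 | step 8 | (2-chloro-4-iodo-5-methoxy-3,6-dimethylphenoxy)tri(propan-2-yl)silane | COc1c(I)c(C)c(Cl)c(O[Si](C(C)C)(C(C)C)C(C)C)c1C
F8 | step 8 | methyl 4-({3-chloro-6-methoxy-2,5-dimethyl-4-[tri(propan-2-yl)silyloxy]benzoyl}oxy)-2-hydroxy-3,5,6-trimethylbenzoate | COC(=O)c1c(C)c(C)c(OC(=O)c2c(C)c(Cl)c(O[Si](C(C)C)(C(C)C)C(C)C)c(C)c2OC)c(C)c1O
A1 | alternative 1 | methyl 2-hydroxy-3,5,6-trimethyl-4-[tri(propan-2-yl)silyloxy]benzoate | COC(=O)c1c(C)c(C)c(O[Si](C(C)C)(C(C)C)C(C)C)c(C)c1O
A2 | alternative 1 | methyl (2E)-5-diazo-3-methyl-4-oxohex-2-enoate | COC(=O)/C=C(C)/C(=O)C(C)=[N+]=[N-]
A3 | alternative 1 | tri(propan-2-yl)(prop-1-yn-1-yloxy)silane | CC#CO[Si](C(C)C)(C(C)C)C(C)C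
A4 | alternative 2 | methyl 2-hydroxy-4-[(4-hydroxy-2-methoxy-3,6-dimethylbenzoyl)oxy]-3,5,6-trimethylbenzoate | COC(=O)c1c(C)c(C)c(OC(=O)c2c(C)cc(O)c(C)c2OC)c(C)c1O
A5 | alternative 2 | methyl 4-(but-2-ynoyloxy)-2-hydroxy-3,5,6-trimethylbenzoate | CC#CC(=O)Oc1c(C)c(C)c(C(=O)OC)c(O)c1C
A6 | alternative 2 | [(4,4-dimethoxy-3-methylbuta-1,3-dien-2-yl)oxy]trimethylsilane | COC(OC)=C(C)C(=C)O[Si](C)(C)C
A7 | alternative 3 | methyl 2-(benzyloxy)-4-[(2,4-dihydroxy-3,6-dimethylbenzoyl)oxy]-3,5,6-trimethylbenzoate | COC(=O)c1c(C)c(C)c(OC(=O)c2c(C)cc(O)c(C)c2O)c(C)c1OCc1ccccc1
A8 | alternative 3 | 6-(3,5-dioxohexan-2-yl)-2,2-dimethyl-4H-1,3-dioxin-4-one (racemic) | CC(=O)CC(=O)C(C)C1=CC(=O)OC(C)(C)O1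
A9 | alternative 3 | methyl 2-(benzyloxy)-4-hydroxy-3,5,6-trimethylbenzoate | COC(=O)c1c(C)c(C)c(O)c(C)c1OCc1ccccc1
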